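## The problem

The target (21) is an ester of two acids. One is (R)-3-(4-hydroxy-3-methoxyphenyl)lactic acid (ring C). The other is an E-cinnamic acid whose aryl group is a 2,3-dihydro-1,4-benzodioxine: ring A fused to a dioxane that carries a carboxyl group at C2 and a 3,4-dihydroxyphenyl group (ring B) at C3, with the propenoate at C7. Of the three stereocentres, the lactate carbon (R) is ten bonds from the dioxane and can neither steer nor be steered, so it has to come from the chiral pool. C2 and C3 (both R, substituents cis) are neighbours and must be set in one event, the relative configuration by a stereospecific process and the absolute one by a catalyst. The cis arrangement is the less stable one: C2–H is alpha to a carbonyl and an aryloxy group, with the O4 phenoxide in the beta position, so a C2 ester or aldehyde that meets base can epimerise to trans or open the ring by elimination. Once the para hydroxyl of ring B is free, base can break the benzylic C3–O4 bond through a quinone methide and strong acid can ionise it. The ester between the two acids forbids saponification, the cinnamate double bond forbids hydrogenolysis, and the unmasked catechol and guaiacol forbid oxidants, so C2 must reach the acid level late and all protecting groups must fall in one operation that is neither basic nor reductive. The feature that opens the molecule is that O1 and O4 are the two oxygens of the ring A catechol and bridge a two-carbon unit, C2–C3, with cis substituents: the imprint of a suprafacial [4+2] addition of an ortho-quinone, through its O=C–C=O unit, to a Z-alkene. A formyl group at C7, para to O4, polarises that quinone and later becomes the cinnamate.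

## Retrosynthesis

**Unmasking, 21 from 20.** The last cut removes only protecting groups: two aryl tert-butyl carbonates on ring B, a 4-methoxybenzyl ester on the lactate carboxyl and a 4-methoxybenzyl ether on ring C. All four are acid-labile, so a single treatment with trifluoroacetic acid should suffice; base, hydrogen and fluoride, each of which threatens a different part of 21, are avoided. Compound 20 is no simpler in skeleton but is robust. The forward step asks only that the benzyl cations be trapped.

**C2 oxidation level, 20 from 18 (through 19) and 18 from 17.** The C2 carboxyl is traced back to a primary alcohol and that to a silyl ether. The neighbouring choice, carrying C2 as an ester from the ring-forming step, would expose an epimerisable and eliminable centre to every later base. At the alcohol level C2 is inert. The forward oxidation must be mild enough that the transient aldehyde 19 does not epimerise.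

**Cα=Cβ of the cinnamate, 17 from 8 and 16.** Cutting the alkene gives aldehyde 8 and phosphonate 16; a Horner–Wadsworth–Emmons reaction joins the halves and sets the E geometry in one step. Cutting the ester C–O bond instead would need a free cinnamic acid and one more protecting-group change. A Heck disconnection would put a halide at C7 in place of the formyl group that directs the ring-forming step. The precursor 8 has lost half the molecule.

**Lactate arm, 16 from 14 and 15; 14 from 13; 13 from 10 and 11 through 12; 10 from 9.** Phosphonate 16 is the ester of alcohol 14 with acid 15. Ester 14 comes from methyl ester 13 by ester exchange, which installs the acid-labile ester. The aryl–CH2 bond of 13 is cut to Grignard reagent 12 (from bromide 10, the protected form of phenol 9) and methyl (R)-glycidate 11, so the stereocentre is bought, not made. Asymmetric reduction of an aryl pyruvate or dihydroxylation and deoxygenation of a cinnamate would be longer.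

**Dioxane ring, 8 from 7 and 5.** O1–C2 and O4–C3 are cut together. This removes the ring and both ring stereocentres at once and leaves ortho-quinone 7 and Z-alkene 5, neither with a stereocentre. Stepwise alternatives (ether formation, then closure) need a chiral three-carbon piece and two separate C–O bond formations. The forward reaction must be regioselective (O4 to the benzylic carbon), transfer Z to cis, and differentiate the alkene faces. Ring B carries two carbonate groups so that C3 never becomes a free cation. The primary oxygen is silylated so that the alkene stays electron-rich enough to react.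

**The partners, 7 from 6; 5 from 4; 4 from 2 and 3; 2 from 1.** Quinone 7 is made in the flask from 3,4-dihydroxybenzaldehyde 6. Alkene 5 comes from alkyne 4 by semihydrogenation, and 4 from aryl bromide 2 and the silylated propargyl alcohol 3 by Sonogashira coupling. Bromide 2 is 4-bromocatechol 1 with both hydroxyls acylated.

## Roads not taken

**Alternative 1: one-carbon ring expansion of a catechol benzylidene acetal.** The cut is at O1–C2 and C2–C3. The 2-aryl-1,3-benzodioxole A1, already carrying the whole cinnamoyl lactate arm, would meet a copper carbenoid from diazoacetate A2 (Cu(MeCN)4PF6, monovalent copper, chiral bis(oxazoline)). The carbenoid forms an oxonium ylide at O1 and the acetal carbon shifts to the carbenoid carbon, expanding the five-membered ring to the dioxane of A3.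

- Merits: it is the most convergent of the four. A1 is one acetalisation away from simple parts, C2 arrives at the acid level, and A3 is one deprotection from 21. In step count after the key step it beats the chosen plan (one step against four).
- Weak points: the two acetal oxygens differ only in being meta or para to a distant acrylate, so ylide formation at O1 over O4 is weakly biased. The [1,2]-shift of such ylides (Stevens type) tends to pass through a radical or ion pair, so the cis relation would be set by recombination and not by geometry. The acetal carbon of A1 is itself a stereocentre, so the catalyst would have to control both new centres against it. The cinnamate alkene and benzylic C–H bonds are competing carbenoid targets. The final fluoride treatment would act on a cis C2 ester.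
- Comparison: the chosen plan sets against this a cis relation tied to alkene geometry, a regiochemistry driven by a formyl group in direct conjugation with one oxygen, and a stereochemical risk that is met early on cheap material, not at the last bond.

**Alternative 2: cis-glycidate opening, then Mitsunobu closure with inversion.** The forward closure forms O1–C2. The cis-glycidate A4 would be opened at the benzylic carbon by the 4-hydroxyl of 6 to give hydroxy ether A5. PPh3 and diisopropyl azodicarboxylate then activate the C2 hydroxyl and the remaining phenol displaces it with inversion, giving A6.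

- Merits: every step is a known reaction type. Two clean inversions from an enantiopure cis-epoxide guarantee cis, the phenol acidities fix the regiochemistry, and C2 is at the acid level from the start, so no oxidation is needed. In certainty and in oxidation-state economy this road is better than the chosen one.
- Weak points: enantiopure A4 needs several steps of its own (a Z-cinnamate and its asymmetric epoxidation). Opening an electron-rich aryl epoxide can drift toward ionisation at C3. From A6 onward the cis C2 ester must survive the base of the olefination at the 7-formyl group.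
- Comparison: the chosen plan makes the ring and both centres in one convergent step from two achiral partners, and keeps C2 at the alcohol level through the basic olefination. The logic of this alternative is kept in reserve as the fallback for the key step.

**Alternative 3: asymmetric oxa-Michael closure onto an alpha-aryloxy cinnamate.** The cut is at O4–C3. In A7 the ring A phenol would add to the beta carbon under a chiral bifunctional iminophosphorane base, a 6-endo closure; protonation of the enolate sets C2 and gives A8.

- Merits: A7 is easy to assemble, the step is catalytic, the ester level at C2 is in place, and the bromide at C7 is a handle for a later alkenylation. Its need for an untested asymmetric step is no greater than that of the chosen plan.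
- Weak points: the acceptor is deactivated by the alpha-aryloxy group and an electron-rich beta-aryl group. C2 is set by a protonation whose kinetic sense is open and whose thermodynamic sense is trans. The addition is reversible under the base that catalyses it, which erodes both cis and enantiomeric purity. The later palladium-catalysed alkenylation again heats a cis C2 ester with base.
- Comparison: the chosen plan derives cis from the alkene geometry, which this road cannot, and it never carries a C2 ester. Both are of similar length.

Key step: step 4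

Remark on numbering: the benzodioxane is numbered throughout as in the target acid (O1, C2 with the one-carbon substituent, C3 with ring B, O4, side chain at C7), also in intermediates.

Assumption: the facial sense of the copper–bis(oxazoline) complex in step 4 cannot be predicted with confidence; the ligand 2,2'-(propane-2,2-diyl)bis(4-tert-butyl-4,5-dihydrooxazole) ("tBu-box") is used as the enantiomer that favours 8.

Remark: silyl ether 3 is taken as a purchased compound; it is one silylation away from propargyl alcohol.

## Route

Step 1
Reactants: 1 4-bromocatechol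
Product: 2 4-bromo-1,2-phenylene bis(tert-butyl carbonate)
Conditions: Boc2O (2.3 equiv), DMAP (5 mol %), CH2Cl2, 0 °C → rt
Reagents that add atoms: di-tert-butyl dicarbonate, CC(C)(C)OC(=O)OC(=O)OC(C)(C)C
Why: DMAP-catalysed O-acylation of both phenols. The carbonates make ring B electron-poor, as acetates would, but leave in the final acid step.

Step 2
Reactants: 2 4-bromo-1,2-phenylene bis(tert-butyl carbonate); 3 tert-butyldimethyl(prop-2-yn-1-yloxy)silane
Product: 4 4-{3-[tert-butyl(dimethyl)silyl]oxyprop-1-yn-1-yl}-1,2-phenylene bis(tert-butyl carbonate)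
Conditions: PdCl2(PPh3)2 (3 mol %), CuI (5 mol %), Et3N, THF, 60 °C
Reagents that add atoms: none
Why: Sonogashira coupling of an aryl bromide with a terminal alkyne; the tertiary amine does not attack aryl carbonates.

Step 3
Reactants: 4 4-{3-[tert-butyl(dimethyl)silyl]oxyprop-1-yn-1-yl}-1,2-phenylene bis(tert-butyl carbonate)
Product: 5 4-{(1Z)-3-[tert-butyl(dimethyl)silyl]oxyprop-1-en-1-yl}-1,2-phenylene bis(tert-butyl carbonate)
Conditions: H2 (1 atm), Pd/CaCO3 poisoned with Pb(OAc)2, quinoline, EtOAc, rt
Reagents that add atoms: none
Why: Lindlar semihydrogenation; syn delivery of hydrogen on the poisoned palladium surface should give the Z-alkene, and the reaction is stopped after one equivalent.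

Step 4
Reactants: 6 3,4-dihydroxybenzaldehyde; 5 4-{(1Z)-3-[tert-butyl(dimethyl)silyl]oxyprop-1-en-1-yl}-1,2-phenylene bis(tert-butyl carbonate)
Product: 8 (2S,3R)-3-[3,4-bis(tert-butoxycarbonyloxy)phenyl]-2-{[tert-butyl(dimethyl)silyl]oxymethyl}-2,3-dihydro-1,4-benzodioxine-7-carbaldehyde, via 4-formyl-1,2-benzoquinone 7 (not isolated)
Conditions: 6 (1.5 equiv), Ag2O, Na2SO4, Et2O/THF, −20 °C, dark; cold filtration, slow addition to 5, Cu(OTf)2 (10 mol %), tBu-box (11 mol %, the enantiomer that gives 8), 4 Å MS, CH2Cl2, −78 → −20 °C
Reagents that add atoms: none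
Why: Proposed new method: Ag2O (monovalent silver) oxidises catechol 6 to quinone 7, which is filtered cold so that no basic silver oxide or silver salt meets the catalyst; 7 then binds Cu(OTf)2 (divalent copper) with the bis(oxazoline) through both carbonyl oxygens, which lowers its LUMO, and its O=C–C=O unit adds to the Z-alkene of 5 in an inverse-demand hetero-Diels–Alder reaction. The closest known reaction types are the uncatalysed [4+2] addition of ortho-quinones to styrenes and enol ethers giving 1,4-benzodioxanes, in which alkene geometry can be retained, and copper–bis(oxazoline) catalysis of hetero-Diels–Alder reactions of chelating 1,2-dicarbonyl heterodienes. The dioxane ring closes in the cycloaddition itself, with O1–C2 and O4–C3 both formed on one face of the alkene. The transition state should be asynchronous: the alkene carbon remote from ring B bonds to the oxygen meta to the formyl group because the charge building on the other oxygen is stabilised by the para formyl group, so O1 takes C2 and O4 takes benzylic C3. The cis relation of C2 and C3 is controlled by the Z geometry of 5 through suprafacial addition, and the two carbonates on ring B keep C3 from becoming a free cation that could rotate before closure. The absolute configuration of both centres is set together by the ligand, whose tert-butyl groups should make one orientation of the unsymmetrical alkene over the chelated quinone the easier one. The step needs heterodiene over carbodiene reactivity, the stated regiochemistry, cis transfer and face selection, secured respectively by the electron-rich alkene, the formyl group, the acyl-protected ring B and the chelated chiral Lewis acid.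

Step 5
Reactants: 9 4-bromo-2-methoxyphenol
Product: 10 4-bromo-2-methoxy-1-[(4-methoxyphenyl)methoxy]benzene
Conditions: 4-methoxybenzyl chloride, K2CO3, DMF, rt
Reagents that add atoms: 4-methoxybenzyl chloride, COc1ccc(CCl)cc1
Why: Williamson ether synthesis; the benzyl ether survives the Grignard step and leaves with acid at the end.

Step 6
Reactants: 10 4-bromo-2-methoxy-1-[(4-methoxyphenyl)methoxy]benzene; 11 methyl (R)-glycidate
Product: 13 methyl (2R)-2-hydroxy-3-{3-methoxy-4-[(4-methoxyphenyl)methoxy]phenyl}propanoate, via arylmagnesium bromide 12 (not isolated)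
Conditions: Mg, I2 (cat.), THF, rt; then CuI (10 mol %), 11, THF, −40 → −20 °C; aq. NH4Cl
Reagents that add atoms: none
Why: Copper-catalysed Grignard opening of the epoxide at its unsubstituted carbon, which at low temperature should outrun addition to the ester. The stereocentre of 11 is not touched, so the R configuration is carried into 13.

Step 7
Reactants: 13 methyl (2R)-2-hydroxy-3-{3-methoxy-4-[(4-methoxyphenyl)methoxy]phenyl}propanoate
Product: 14 (4-methoxyphenyl)methyl (2R)-2-hydroxy-3-{3-methoxy-4-[(4-methoxyphenyl)methoxy]phenyl}propanoate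
Conditions: 4-methoxybenzyl alcohol (5 equiv), Ti(OiPr)4 (10 mol %), toluene, 90 °C, removal of MeOH
Reagents that add atoms: 4-methoxybenzyl alcohol, COc1ccc(CO)cc1
Why: Titanate-catalysed transesterification, a neutral process that exchanges alpha-hydroxy esters without touching the stereocentre; it installs the acid-labile ester.

Step 8
Reactants: 14 (4-methoxyphenyl)methyl (2R)-2-hydroxy-3-{3-methoxy-4-[(4-methoxyphenyl)methoxy]phenyl}propanoate; 15 (diethoxyphosphoryl)acetic acid
Product: 16 (4-methoxyphenyl)methyl (2R)-2-{[(diethoxyphosphoryl)acetyl]oxy}-3-{3-methoxy-4-[(4-methoxyphenyl)methoxy]phenyl}propanoate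
Conditions: EDC·HCl, DMAP (10 mol %), CH2Cl2, 0 °C → rt
Reagents that add atoms: none
Why: Steglich esterification; acylation at oxygen leaves the C–O bond of the stereocentre intact.

Step 9
Reactants: 8 (2S,3R)-3-[3,4-bis(tert-butoxycarbonyloxy)phenyl]-2-{[tert-butyl(dimethyl)silyl]oxymethyl}-2,3-dihydro-1,4-benzodioxine-7-carbaldehyde; 16 (4-methoxyphenyl)methyl (2R)-2-{[(diethoxyphosphoryl)acetyl]oxy}-3-{3-methoxy-4-[(4-methoxyphenyl)methoxy]phenyl}propanoate
Product: 17 (4-methoxyphenyl)methyl (2R)-2-{[(2E)-3-{(2S,3R)-3-[3,4-bis(tert-butoxycarbonyloxy)phenyl]-2-{[tert-butyl(dimethyl)silyl]oxymethyl}-2,3-dihydro-1,4-benzodioxin-7-yl}prop-2-enoyl]oxy}-3-{3-methoxy-4-[(4-methoxyphenyl)methoxy]phenyl}propanoate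
Conditions: LiCl, iPr2NEt, MeCN, rt
Reagents that add atoms: none
Why: Horner–Wadsworth–Emmons olefination in its LiCl/amine variant, E-selective for a stabilised phosphonate. The base is too weak to touch the lactate alpha-hydrogen, and C2 of 8 is still at the alcohol level, so nothing in the ring can epimerise.

Step 10
Reactants: 17 the silyl ether from step 9
Product: 18 (4-methoxyphenyl)methyl (2R)-2-{[(2E)-3-{(2S,3R)-3-[3,4-bis(tert-butoxycarbonyloxy)phenyl]-2-(hydroxymethyl)-2,3-dihydro-1,4-benzodioxin-7-yl}prop-2-enoyl]oxy}-3-{3-methoxy-4-[(4-methoxyphenyl)methoxy]phenyl}propanoate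
Conditions: HF·pyridine, pyridine, THF, 0 °C → rt
Reagents that add atoms: none
Why: Fluoride cleavage of a primary silyl ether under buffered, weakly acidic conditions that should spare the carbonates, the benzyl groups and both esters.

Step 11
Reactants: 18 the primary alcohol from step 10
Product: 20 (2R,3R)-3-[3,4-bis(tert-butoxycarbonyloxy)phenyl]-7-[(1E)-3-{[(2R)-1-[(4-methoxyphenyl)methoxy]-3-{3-methoxy-4-[(4-methoxyphenyl)methoxy]phenyl}-1-oxopropan-2-yl]oxy}-3-oxoprop-1-en-1-yl]-2,3-dihydro-1,4-benzodioxine-2-carboxylic acid, via C2 aldehyde 19 (not isolated)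
Conditions: TEMPO (20 mol %), PhI(OAc)2 (2.5 equiv), CH2Cl2/H2O (2:1), rt
Reagents that add atoms: water, O
Why: Oxoammonium-mediated oxidation of a primary alcohol to the acid with PhI(OAc)2 (trivalent iodine) as terminal oxidant. The electron-poor alpha-aryloxy aldehyde 19 should hydrate and oxidise on quickly in a weakly acidic medium, which is what protects the cis C2 centre; the change of descriptor from S to R is only a change of substituent priority.

Step 12
Reactants: 20 the protected acid from step 11
Product: 21 target
Conditions: TFA/CH2Cl2 (1:4), anisole (20 equiv), 0 °C → rt; reverse-phase chromatography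
Reagents that add atoms: none
Why: Acidolysis. The 4-methoxybenzyl ester and ether should ionise first, while ring B is still deactivated, and anisole traps the cations; the aryl tert-butyl carbonates then lose isobutene and CO2. No base, reductant or nucleophile meets the ester link, the alkene or C2.

## Compound list

1 | 4-bromocatechol (4-bromobenzene-1,2-diol) | Oc1ccc(Br)cc1O | starting material
2 | 4-bromo-1,2-phenylene bis(tert-butyl carbonate) | CC(C)(C)OC(=O)Oc1ccc(Br)cc1OC(=O)OC(C)(C)C | intermediate
3 | tert-butyldimethyl(prop-2-yn-1-yloxy)silane | C#CCO[Si](C)(C)C(C)(C)C | starting material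
4 | 4-{3-[tert-butyl(dimethyl)silyl]oxyprop-1-yn-1-yl}-1,2-phenylene bis(tert-butyl carbonate) | CC(C)(C)OC(=O)Oc1ccc(C#CCO[Si](C)(C)C(C)(C)C)cc1OC(=O)OC(C)(C)C | intermediate
5 | 4-{(1Z)-3-[tert-butyl(dimethyl)silyl]oxyprop-1-en-1-yl}-1,2-phenylene bis(tert-butyl carbonate) | CC(C)(C)[Si](C)(C)OC/C=C\c1ccc(OC(=O)OC(C)(C)C)c(OC(=O)OC(C)(C)C)c1 | intermediate
6 | 3,4-dihydroxybenzaldehyde | O=Cc1ccc(O)c(O)c1 | starting material
7 | 4-formyl-1,2-benzoquinone (formed in the flask) | O=CC1=CC(=O)C(=O)C=C1 | intermediate
8 | (2S,3R)-3-[3,4-bis(tert-butoxycarbonyloxy)phenyl]-2-{[tert-butyl(dimethyl)silyl]oxymethyl}-2,3-dihydro-1,4-benzodioxine-7-carbaldehyde (cis) | O=Cc1ccc2c(c1)O[C@@H](CO[Si](C)(C)C(C)(C)C)[C@@H](c1ccc(OC(=O)OC(C)(C)C)c(OC(=O)OC(C)(C)C)c1)O2 | intermediate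
9 | 4-bromo-2-methoxyphenol | COc1cc(Br)ccc1O | starting material
10 | 4-bromo-2-methoxy-1-[(4-methoxyphenyl)methoxy]benzene | COc1ccc(COc2ccc(Br)cc2OC)cc1 | intermediate
11 | methyl (R)-glycidate | COC(=O)[C@H]1CO1 | starting material
12 | {3-methoxy-4-[(4-methoxyphenyl)methoxy]phenyl}magnesium bromide (formed in the flask) | COc1ccc(COc2ccc([Mg]Br)cc2OC)cc1 | intermediate
13 | methyl (2R)-2-hydroxy-3-{3-methoxy-4-[(4-methoxyphenyl)methoxy]phenyl}propanoate | COC(=O)[C@H](O)Cc1ccc(OCc2ccc(OC)cc2)c(OC)c1 | intermediate
14 | (4-methoxyphenyl)methyl (2R)-2-hydroxy-3-{3-methoxy-4-[(4-methoxyphenyl)methoxy]phenyl}propanoate | COc1ccc(COC(=O)[C@H](O)Cc2ccc(OCc3ccc(OC)cc3)c(OC)c2)cc1 | intermediate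
15 | (diethoxyphosphoryl)acetic acid | CCOP(=O)(CC(=O)O)OCC | starting material
16 | (4-methoxyphenyl)methyl (2R)-2-{[(diethoxyphosphoryl)acetyl]oxy}-3-{3-methoxy-4-[(4-methoxyphenyl)methoxy]phenyl}propanoate | CCOP(=O)(CC(=O)O[C@H](Cc1ccc(OCc2ccc(OC)cc2)c(OC)c1)C(=O)OCc1ccc(OC)cc1)OCC | intermediate
17 | (4-methoxyphenyl)methyl (2R)-2-{[(2E)-3-{(2S,3R)-3-[3,4-bis(tert-butoxycarbonyloxy)phenyl]-2-{[tert-butyl(dimethyl)silyl]oxymethyl}-2,3-dihydro-1,4-benzodioxin-7-yl}prop-2-enoyl]oxy}-3-{3-methoxy-4-[(4-methoxyphenyl)methoxy]phenyl}propanoate | COc1cc(C[C@@H](OC(=O)/C=C/c2ccc3c(c2)O[C@@H](CO[Si](C)(C)C(C)(C)C)[C@@H](c2ccc(OC(=O)OC(C)(C)C)c(OC(=O)OC(C)(C)C)c2)O3)C(=O)OCc2ccc(OC)cc2)ccc1OCc1ccc(OC)cc1 | intermediate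
18 | (4-methoxyphenyl)methyl (2R)-2-{[(2E)-3-{(2S,3R)-3-[3,4-bis(tert-butoxycarbonyloxy)phenyl]-2-(hydroxymethyl)-2,3-dihydro-1,4-benzodioxin-7-yl}prop-2-enoyl]oxy}-3-{3-methoxy-4-[(4-methoxyphenyl)methoxy]phenyl}propanoate | COc1cc(C[C@@H](OC(=O)/C=C/c2ccc3c(c2)O[C@@H](CO)[C@@H](c2ccc(OC(=O)OC(C)(C)C)c(OC(=O)OC(C)(C)C)c2)O3)C(=O)OCc2ccc(OC)cc2)ccc1OCc1ccc(OC)cc1 | intermediate
19 | (4-methoxyphenyl)methyl (2R)-2-{[(2E)-3-{(2R,3R)-3-[3,4-bis(tert-butoxycarbonyloxy)phenyl]-2-formyl-2,3-dihydro-1,4-benzodioxin-7-yl}prop-2-enoyl]oxy}-3-{3-methoxy-4-[(4-methoxyphenyl)methoxy]phenyl}propanoate (formed in the flask) | COc1cc(C[C@@H](OC(=O)/C=C/c2ccc3c(c2)O[C@@H](C=O)[C@@H](c2ccc(OC(=O)OC(C)(C)C)c(OC(=O)OC(C)(C)C)c2)O3)C(=O)OCc2ccc(OC)cc2)ccc1OCc1ccc(OC)cc1 | intermediate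
20 | (2R,3R)-3-[3,4-bis(tert-butoxycarbonyloxy)phenyl]-7-[(1E)-3-{[(2R)-1-[(4-methoxyphenyl)methoxy]-3-{3-methoxy-4-[(4-methoxyphenyl)methoxy]phenyl}-1-oxopropan-2-yl]oxy}-3-oxoprop-1-en-1-yl]-2,3-dihydro-1,4-benzodioxine-2-carboxylic acid | COc1cc(C[C@@H](OC(=O)/C=C/c2ccc3c(c2)O[C@@H](C(=O)O)[C@@H](c2ccc(OC(=O)OC(C)(C)C)c(OC(=O)OC(C)(C)C)c2)O3)C(=O)OCc2ccc(OC)cc2)ccc1OCc1ccc(OC)cc1 | intermediate
21 | target | COc1cc(C[C@@H](OC(=O)/C=C/c2ccc3c(c2)O[C@@H](C(=O)O)[C@@H](c2ccc(O)c(O)c2)O3)C(=O)O)ccc1O | target

## Step count and risks

Total: 12 steps. Longest linear sequence: 8 steps (steps 1–4 and 9–12; the branch through steps 5–8 and 9–12 is equally long).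

**Step 4 (key step; the one step with the new-method label).** Three things may go wrong. The very electrophilic quinone may condense with itself faster than it adds to a twisted, carbonate-deactivated Z-styrene. Bond formation under the Lewis acid may become stepwise, with rotation at C3 before closure and leakage to trans. Most likely of all, face selection may be weak, because the ligand sits in the plane of the chelate while the alkene approaches from above it. The fallback uses known reactions only; it sets out from 5 and 6 and returns at 8. A Jacobsen–Katsuki epoxidation of 5 (mCPBA, N-methylmorpholine N-oxide, the chiral [N,N'-bis(3,5-di-tert-butylsalicylidene)cyclohexane-1,2-diaminato]MnCl complex of trivalent manganese in the enantiomeric form that oxidises the required face, CH2Cl2, −78 °C) should give the cis-epoxide tert-butyl{[(2R,3S)-3-[3,4-bis(tert-butoxycarbonyloxy)phenyl]oxiran-2-yl]methoxy}dimethylsilane F1. The more acidic 4-hydroxyl of 6, as its caesium phenoxide (Cs2CO3, DMF, 50 °C), should open F1 at the benzylic carbon with inversion, since the other carbon is retarded by its CH2O neighbour, to give 4-{(1R,2R)-1-[3,4-bis(tert-butoxycarbonyloxy)phenyl]-3-[tert-butyl(dimethyl)silyl]oxy-2-hydroxypropoxy}-3-hydroxybenzaldehyde F2. A Mitsunobu reaction (PPh3, diisopropyl azodicarboxylate, THF, 0 °C) then closes O1–C2 with inversion and gives 8. Two inversions on a cis-epoxide give the cis ring without any reliance on a concerted cycloaddition.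

**Step 12.** The concern is the last minutes of the acidolysis. Once ring B is unmasked, the benzylic C3–O4 bond of a 3,4-dihydroxybenzyl aryl ether sits in strong acid and may ionise, with cis-to-trans leakage; the carbonates may also need longer than the benzyl groups, which prolongs that exposure. The fallback sets out from 20 and returns at 21, and separates the two kinds of group. Dilute TFA (2–5 %) with anisole at 0 °C should remove only the two 4-methoxybenzyl groups and give (2R,3R)-3-[3,4-bis(tert-butoxycarbonyloxy)phenyl]-7-[(1E)-3-{[(1R)-1-carboxy-2-(4-hydroxy-3-methoxyphenyl)ethyl]oxy}-3-oxoprop-1-en-1-yl]-2,3-dihydro-1,4-benzodioxine-2-carboxylic acid F3. TMSOTf with 2,6-lutidine in CH2Cl2 at 0 °C should then take the carbonates out by silyl transfer and not by protonolysis (loss of isobutene and CO2), giving the pentakis(trimethylsilyl) derivative of the target, F4, which is not isolated. Neutral methanolysis of F4 releases 21, so the free catechol never sits in protic acid.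

**Step 9.** The aryl aldehyde of 8 is electron-rich and slow. During a long reaction the amine and chloride may strip an aryl carbonate, or the phosphonate carbanion may cyclise onto the neighbouring benzyl ester (a five-membered tetronate). The fallback sets out from 14 and returns at 17 and uses no base. Addition of alcohol 14 to (triphenylphosphoranylidene)ketene in toluene at 60 °C should give the stabilised ylide (4-methoxyphenyl)methyl (2R)-3-{3-methoxy-4-[(4-methoxyphenyl)methoxy]phenyl}-2-{[(triphenyl-λ5-phosphanylidene)acetyl]oxy}propanoate F5, and a Wittig reaction of F5 with 8 in the same solvent should give the E-alkene 17.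

**Step 11.** Aldehyde 19 may epimerise at C2, or expel the O4 phenoxide, before it is hydrated and oxidised; the oxidant may also attack the electron-rich 4-methoxybenzyl groups of the lactate arm. The fallback changes the order of events so that only the small bicyclic core meets the oxidant; it sets out from 8 and returns at 20. HF·pyridine should give (2S,3R)-3-[3,4-bis(tert-butoxycarbonyloxy)phenyl]-2-(hydroxymethyl)-2,3-dihydro-1,4-benzodioxine-7-carbaldehyde F6. The same TEMPO/PhI(OAc)2 oxidation, to which the unhydrated aryl aldehyde is inert, should pass through (2R,3R)-3-[3,4-bis(tert-butoxycarbonyloxy)phenyl]-2,3-dihydro-1,4-benzodioxine-2,7-dicarbaldehyde F7 (not isolated) to (2R,3R)-3-[3,4-bis(tert-butoxycarbonyloxy)phenyl]-7-formyl-2,3-dihydro-1,4-benzodioxine-2-carboxylic acid F8, on which the integrity of C2 can be checked on a simple compound. Olefination of F8 with 16 (LiCl, one further equivalent of iPr2NEt) then gives 20 directly; C2 is protected from epimerisation as its carboxylate.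

## Further compounds

F1 | step 4 | tert-butyl{[(2R,3S)-3-[3,4-bis(tert-butoxycarbonyloxy)phenyl]oxiran-2-yl]methoxy}dimethylsilane | CC(C)(C)[Si](C)(C)OC[C@H]1O[C@H]1c1ccc(OC(=O)OC(C)(C)C)c(OC(=O)OC(C)(C)C)c1
F2 | step 4 | 4-{(1R,2R)-1-[3,4-bis(tert-butoxycarbonyloxy)phenyl]-3-[tert-butyl(dimethyl)silyl]oxy-2-hydroxypropoxy}-3-hydroxybenzaldehyde | O=Cc1ccc(O[C@H](c2ccc(OC(=O)OC(C)(C)C)c(OC(=O)OC(C)(C)C)c2)[C@H](O)CO[Si](C)(C)C(C)(C)C)c(O)c1
F3 | step 12 | (2R,3R)-3-[3,4-bis(tert-butoxycarbonyloxy)phenyl]-7-[(1E)-3-{[(1R)-1-carboxy-2-(4-hydroxy-3-methoxyphenyl)ethyl]oxy}-3-oxoprop-1-en-1-yl]-2,3-dihydro-1,4-benzodioxine-2-carboxylic acid | COc1cc(C[C@@H](OC(=O)/C=C/c2ccc3c(c2)O[C@@H](C(=O)O)[C@@H](c2ccc(OC(=O)OC(C)(C)C)c(OC(=O)OC(C)(C)C)c2)O3)C(=O)O)ccc1O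
F4 | step 12 | pentakis(trimethylsilyl) derivative of the target (two silyl esters, three aryl silyl ethers) | COc1cc(C[C@@H](OC(=O)/C=C/c2ccc3c(c2)O[C@@H](C(=O)O[Si](C)(C)C)[C@@H](c2ccc(O[Si](C)(C)C)c(O[Si](C)(C)C)c2)O3)C(=O)O[Si](C)(C)C)ccc1O[Si](C)(C)C
F5 | step 9 | (4-methoxyphenyl)methyl (2R)-3-{3-methoxy-4-[(4-methoxyphenyl)methoxy]phenyl}-2-{[(triphenyl-λ5-phosphanylidene)acetyl]oxy}propanoate | COc1ccc(COC(=O)[C@@H](Cc2ccc(OCc3ccc(OC)cc3)c(OC)c2)OC(=O)C=P(c2ccccc2)(c2ccccc2)c2ccccc2)cc1
F6 | step 11 | (2S,3R)-3-[3,4-bis(tert-butoxycarbonyloxy)phenyl]-2-(hydroxymethyl)-2,3-dihydro-1,4-benzodioxine-7-carbaldehyde | O=Cc1ccc2c(c1)O[C@@H](CO)[C@@H](c1ccc(OC(=O)OC(C)(C)C)c(OC(=O)OC(C)(C)C)c1)O2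
F7 | step 11 | (2R,3R)-3-[3,4-bis(tert-butoxycarbonyloxy)phenyl]-2,3-dihydro-1,4-benzodioxine-2,7-dicarbaldehyde | O=Cc1ccc2c(c1)O[C@@H](C=O)[C@@H](c1ccc(OC(=O)OC(C)(C)C)c(OC(=O)OC(C)(C)C)c1)O2
F8 | step 11 | (2R,3R)-3-[3,4-bis(tert-butoxycarbonyloxy)phenyl]-7-formyl-2,3-dihydro-1,4-benzodioxine-2-carboxylic acid | O=Cc1ccc2c(c1)O[C@@H](C(=O)O)[C@@H](c1ccc(OC(=O)OC(C)(C)C)c(OC(=O)OC(C)(C)C)c1)O2
A1 | alternative 1 | 2-(trimethylsilyl)ethyl (2R)-2-{[(2E)-3-{2-[3,4-bis(tert-butyldimethylsilyloxy)phenyl]-1,3-benzodioxol-5-yl}prop-2-enoyl]oxy}-3-[4-(tert-butyldimethylsilyloxy)-3-methoxyphenyl]propanoate (acetal carbon not defined) | COc1cc(C[C@@H](OC(=O)/C=C/c2ccc3c(c2)OC(c2ccc(O[Si](C)(C)C(C)(C)C)c(O[Si](C)(C)C(C)(C)C)c2)O3)C(=O)OCC[Si](C)(C)C)ccc1O[Si](C)(C)C(C)(C)C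
A2 | alternative 1 | 2-(trimethylsilyl)ethyl diazoacetate | [N-]=[N+]=CC(=O)OCC[Si](C)(C)C
A3 | alternative 1 | tris(tert-butyldimethylsilyl) ether bis[2-(trimethylsilyl)ethyl] ester of the target | COc1cc(C[C@@H](OC(=O)/C=C/c2ccc3c(c2)O[C@@H](C(=O)OCC[Si](C)(C)C)[C@@H](c2ccc(O[Si](C)(C)C(C)(C)C)c(O[Si](C)(C)C(C)(C)C)c2)O3)C(=O)OCC[Si](C)(C)C)ccc1O[Si](C)(C)C(C)(C)C
A4 | alternative 2 | prop-2-en-1-yl (2S,3S)-3-[3,4-bis(prop-2-en-1-yloxy)phenyl]oxirane-2-carboxylate (cis) | C=CCOC(=O)[C@H]1O[C@H]1c1ccc(OCC=C)c(OCC=C)c1
A5 | alternative 2 | prop-2-en-1-yl (2S,3R)-3-[3,4-bis(prop-2-en-1-yloxy)phenyl]-3-(4-formyl-2-hydroxyphenoxy)-2-hydroxypropanoate | O=Cc1ccc(O[C@H](c2ccc(OCC=C)c(OCC=C)c2)[C@H](O)C(=O)OCC=C)c(O)c1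
A6 | alternative 2 | prop-2-en-1-yl (2R,3R)-3-[3,4-bis(prop-2-en-1-yloxy)phenyl]-7-formyl-2,3-dihydro-1,4-benzodioxine-2-carboxylate | O=Cc1ccc2c(c1)O[C@@H](C(=O)OCC=C)[C@@H](c1ccc(OCC=C)c(OCC=C)c1)O2
A7 | alternative 3 | 2-(trimethylsilyl)ethyl (2Z)-2-(5-bromo-2-hydroxyphenoxy)-3-[3,4-bis(tert-butyldimethylsilyloxy)phenyl]prop-2-enoate | Oc1ccc(Br)cc1O/C(=C\c1ccc(O[Si](C)(C)C(C)(C)C)c(O[Si](C)(C)C(C)(C)C)c1)C(=O)OCC[Si](C)(C)C
A8 | alternative 3 | 2-(trimethylsilyl)ethyl (2R,3R)-7-bromo-3-[3,4-bis(tert-butyldimethylsilyloxy)phenyl]-2,3-dihydro-1,4-benzodioxine-2-carboxylate | Brc1ccc2c(c1)O[C@@H](C(=O)OCC[Si](C)(C)C)[C@@H](c1ccc(O[Si](C)(C)C(C)(C)C)c(O[Si](C)(C)C(C)(C)C)c1)O2
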